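Ring A is a benzoate with the ester on C1, the diaryl ether oxygen on C2 and oxygen on C3 and C5; C2 and C3 with the ether oxygen map onto an α-aryloxyacetate, and C1, C6, C5 and C4 onto methyl 4-oxopent-2-ynoate.
Key disconnections are C1–C2 (Michael addition) and C3–C4 (Claisen closure) of ring A; the ether oxygen is the phenol oxygen of ring B throughout, so no aryl–oxygen bond is made.
The ring B aryloxyacetate comes from 2,6-dihydroxy-4-methylbenzaldehyde by reduction, acetonide formation (one phenol and the benzylic oxygen), chlorination para to the free phenol and O-alkylation with methyl bromoacetate; the ynone comes from methyl propiolate and acetaldehyde.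
After the annulation: silylation of the C5 hydroxyl, methylation of the C3 hydroxyl, acetonide hydrolysis, oxidation of the benzylic carbon of ring B to the carboxylic acid, desilylation.
Ring order: ring B is bought, the protecting 1,3-dioxine ring is closed in step 2, and ring A is closed in step 7.

Key step: step 7

Remark: the carboxyl carbon of ring B is carried as the acetal CH2 of a 4H-1,3-benzodioxine until after the annulation, because a lactone or ester carbonyl ortho to the aryloxyacetate would be attacked by its enolate (5-exo Dieckmann closure to a benzofuran-3-one) and by the methoxide set free in the Claisen closure.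

Step 1
Reactants: 1 2,6-dihydroxy-4-methylbenzaldehyde
Product: 2 2-(hydroxymethyl)-5-methylbenzene-1,3-diol
Conditions: NaBH4, THF/MeOH, 0 °C; pH 7 phosphate buffer
Reagents that add atoms: none
Why: Hydride reduction of the aryl aldehyde (NaBH4 reduction) gives the benzylic alcohol, and the low temperature with a neutral quench should prevent loss of the benzylic oxygen through an ortho-quinone methide; crude 2 is used at once.

Step 2
Reactants: 2 2-(hydroxymethyl)-5-methylbenzene-1,3-diol
Product: 3 2,2,7-trimethyl-4H-1,3-benzodioxin-5-ol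
Conditions: Me2C(OMe)2, PPTS (cat.), acetone, rt
Reagents that add atoms: 2,2-dimethoxypropane, COC(C)(C)OC
Why: Acid-catalysed acetonide formation (transketalisation) closes the six-membered ketal between the benzylic alcohol and one of the two equivalent phenols, which desymmetrises ring B and leaves the other phenol free.

Step 3
Reactants: 3 2,2,7-trimethyl-4H-1,3-benzodioxin-5-ol
Product: 4 8-chloro-2,2,7-trimethyl-4H-1,3-benzodioxin-5-ol
Conditions: N-chlorosuccinimide (1.0 equiv), DMF, 0 °C to rt
Reagents that add atoms: N-chlorosuccinimide, O=C1CCC(=O)N1Cl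
Why: Electrophilic aromatic chlorination of the phenol should take the position para to the free hydroxyl (C8), because a free hydroxyl is a stronger para director than the ketal ether oxygen and both open positions are otherwise alike (each is ortho to the methyl group).

Step 4
Reactants: 4 8-chloro-2,2,7-trimethyl-4H-1,3-benzodioxin-5-ol; 5 methyl bromoacetate
Product: 6 methyl 2-[(8-chloro-2,2,7-trimethyl-4H-1,3-benzodioxin-5-yl)oxy]acetate
Conditions: K2CO3, acetone, 56 °C
Reagents that add atoms: none
Why: Williamson ether synthesis: the phenoxide displaces bromide from the α-bromo ester under weakly basic conditions that leave the ketal and the aryl chloride untouched.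

Step 5
Reactants: 7 methyl propiolate; 8 acetaldehyde
Product: 10 methyl 4-hydroxypent-2-ynoate (racemate), via lithium acetylide 9 (not isolated)
Conditions: n-BuLi, THF, −78 °C; then 8, −78 °C; aq. NH4Cl
Reagents that add atoms: none
Why: Deprotonation of the terminal alkyne at low temperature and 1,2-addition of the lithium acetylide to the aldehyde is the standard route to 4-hydroxy-2-ynoates; the carbinol centre forms as a racemate and is removed in step 6.

Step 6
Reactants: 10 methyl 4-hydroxypent-2-ynoate (racemate)
Product: 11 methyl 4-oxopent-2-ynoate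
Conditions: Dess–Martin periodinane, CH2Cl2, 0 °C to rt
Reagents that add atoms: none
Why: Dess–Martin oxidation of the propargylic alcohol gives the ynone under neutral non-aqueous conditions, which the electrophilic product tolerates.

Step 7
Reactants: 6 methyl 2-[(8-chloro-2,2,7-trimethyl-4H-1,3-benzodioxin-5-yl)oxy]acetate; 11 methyl 4-oxopent-2-ynoate
Product: 14 methyl 2-[(8-chloro-2,2,7-trimethyl-4H-1,3-benzodioxin-5-yl)oxy]-3,5-dihydroxybenzoate, via lithium ester enolate 12 (not isolated), via Michael adduct 13 (not isolated)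
Conditions: LiN(SiMe3)2, THF, −78 °C; 11, −78 to −20 °C; then MeOH, 50 °C; aq. NH4Cl
Reagents that add atoms: none
Why: Proposed new method: the lithium enolate 12 of the aryloxyacetate should add to ynone 11 at the alkyne carbon that carries the ester (β to the ketone, the stronger acceptor), forming C1–C2 and giving, after proton transfer, the dienolate of adduct 13, whose alkene geometry equilibrates. In methanol the minor cross-conjugated methyl ketone enolate should then attack the acetate ester carbon in a 6-(enolexo)-exo-trig Claisen closure (C3–C4), methoxide is lost and the cyclohexenedione tautomerises irreversibly to the resorcinol ring A. The closest known reaction type is the Michael–Claisen annulation of malonates or acetonedicarboxylates with enones and ynones (the dimedone synthesis and related resorcylate syntheses); what is new is a simple α-aryloxy ester enolate as the donor. No stereocentre is formed. The step needs conjugate addition β to the ketone in preference to addition to the ketone carbonyl or proton transfer from the acetyl group, which the doubly activated alkyne, the low temperature and the reversibility of carbonyl addition during the methanol stage should secure. Ring B carries no carbonyl group ortho to the enolate, so no Dieckmann closure can compete, and the ether oxygen stays on ring B throughout.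

Step 8
Reactants: 14 methyl 2-[(8-chloro-2,2,7-trimethyl-4H-1,3-benzodioxin-5-yl)oxy]-3,5-dihydroxybenzoate
Product: 15 methyl 2-[(8-chloro-2,2,7-trimethyl-4H-1,3-benzodioxin-5-yl)oxy]-3-hydroxy-5-[tri(propan-2-yl)silyloxy]benzoate
Conditions: i-Pr3SiCl (1.05 equiv), imidazole, DMF, 0 °C
Reagents that add atoms: chlorotri(propan-2-yl)silane, CC(C)[Si](Cl)(C(C)C)C(C)C
Why: Silylation of a phenol by a bulky silyl chloride is governed by steric access, and the C5 hydroxyl lies between two ring hydrogens whereas the C3 hydroxyl is shielded by the ortho 2,6-disubstituted aryloxy group.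

Step 9
Reactants: 15 methyl 2-[(8-chloro-2,2,7-trimethyl-4H-1,3-benzodioxin-5-yl)oxy]-3-hydroxy-5-[tri(propan-2-yl)silyloxy]benzoate
Product: 16 methyl 2-[(8-chloro-2,2,7-trimethyl-4H-1,3-benzodioxin-5-yl)oxy]-3-methoxy-5-[tri(propan-2-yl)silyloxy]benzoate
Conditions: MeI, K2CO3, acetone, 40 °C
Reagents that add atoms: iodomethane, CI
Why: Williamson methylation of the remaining C3 phenol; the tri(propan-2-yl)silyl aryl ether, the methyl ester and the ketal are stable to K2CO3 in acetone.

Step 10
Reactants: 16 methyl 2-[(8-chloro-2,2,7-trimethyl-4H-1,3-benzodioxin-5-yl)oxy]-3-methoxy-5-[tri(propan-2-yl)silyloxy]benzoate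
Product: 17 methyl 2-[4-chloro-3-hydroxy-2-(hydroxymethyl)-5-methylphenoxy]-3-methoxy-5-[tri(propan-2-yl)silyloxy]benzoate
Conditions: 1 M HCl, THF, rt
Reagents that add atoms: none
Why: Acid hydrolysis of the isopropylidene ketal frees the ring B phenol and the benzylic alcohol, while the silyl aryl ether, the methyl ester and the aryl ethers are stable to dilute aqueous acid at room temperature and water returns any ortho-quinone methide to the alcohol.

Step 11
Reactants: 17 methyl 2-[4-chloro-3-hydroxy-2-(hydroxymethyl)-5-methylphenoxy]-3-methoxy-5-[tri(propan-2-yl)silyloxy]benzoate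
Product: 18 methyl 2-(4-chloro-2-formyl-3-hydroxy-5-methylphenoxy)-3-methoxy-5-[tri(propan-2-yl)silyloxy]benzoate
Conditions: activated MnO2, CH2Cl2, rt
Reagents that add atoms: none
Why: MnO2 oxidises the benzylic alcohol selectively to the aldehyde (benzylic oxidation), which the hydrogen bond to the ortho hydroxyl stabilises, and leaves the aryl methyl group and the silyl-protected ring A untouched.

Step 12
Reactants: 18 methyl 2-(4-chloro-2-formyl-3-hydroxy-5-methylphenoxy)-3-methoxy-5-[tri(propan-2-yl)silyloxy]benzoate
Product: 19 3-chloro-2-hydroxy-6-{2-methoxy-6-(methoxycarbonyl)-4-[tri(propan-2-yl)silyloxy]phenoxy}-4-methylbenzoic acid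
Conditions: NaClO2, NaH2PO4, 2-methyl-2-butene, t-BuOH/H2O, 0 °C to rt
Reagents that add atoms: sodium chlorite, [Na+].[O-]Cl=O
Why: Pinnick oxidation takes the aldehyde to the carboxylic acid without touching the free ortho phenol, and 2-methyl-2-butene scavenges hypochlorous acid so that the electron-rich rings are not chlorinated.

Step 13
Reactants: 19 3-chloro-2-hydroxy-6-{2-methoxy-6-(methoxycarbonyl)-4-[tri(propan-2-yl)silyloxy]phenoxy}-4-methylbenzoic acid
Product: 20 isodihydromaldoxin, 3-chloro-2-hydroxy-6-[4-hydroxy-2-methoxy-6-(methoxycarbonyl)phenoxy]-4-methylbenzoic acid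
Conditions: Bu4NF, AcOH, THF, 0 °C
Reagents that add atoms: none
Why: Fluoride cleaves the aryl silyl ether (Si–F bond formation) and the acetic acid buffer protects the methyl ester and the salicylic acid from base.

Compound list
1 | 2,6-dihydroxy-4-methylbenzaldehyde | Cc1cc(O)c(C=O)c(O)c1 | starting material
2 | 2-(hydroxymethyl)-5-methylbenzene-1,3-diol | Cc1cc(O)c(CO)c(O)c1 | intermediate
3 | 2,2,7-trimethyl-4H-1,3-benzodioxin-5-ol | Cc1cc(O)c2COC(C)(C)Oc2c1 | intermediate
4 | 8-chloro-2,2,7-trimethyl-4H-1,3-benzodioxin-5-ol | Cc1cc(O)c2COC(C)(C)Oc2c1Cl | intermediate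
5 | methyl bromoacetate | COC(=O)CBr | starting material
6 | methyl 2-[(8-chloro-2,2,7-trimethyl-4H-1,3-benzodioxin-5-yl)oxy]acetate | COC(=O)COc1cc(C)c(Cl)c2OC(C)(C)OCc12 | intermediate
7 | methyl propiolate (methyl prop-2-ynoate) | C#CC(=O)OC | starting material
8 | acetaldehyde | CC=O | starting material
9 | methyl 3-lithioprop-2-ynoate (lithium acetylide) | [Li]C#CC(=O)OC | intermediate
10 | methyl 4-hydroxypent-2-ynoate (racemate) | CC(O)C#CC(=O)OC | intermediate
11 | methyl 4-oxopent-2-ynoate | CC(=O)C#CC(=O)OC | intermediate
12 | lithium 2-[(8-chloro-2,2,7-trimethyl-4H-1,3-benzodioxin-5-yl)oxy]-1-methoxyethen-1-olate (enolate geometry not defined) | COC(O[Li])=COc1cc(C)c(Cl)c2OC(C)(C)OCc12 | intermediate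
13 | dimethyl (3E)-2-[(8-chloro-2,2,7-trimethyl-4H-1,3-benzodioxin-5-yl)oxy]-3-(2-oxopropylidene)butanedioate (racemate at C2; present in the flask as its enolate) | COC(=O)C(Oc1cc(C)c(Cl)c2OC(C)(C)OCc12)/C(C(=O)OC)=C\C(C)=O | intermediate
14 | methyl 2-[(8-chloro-2,2,7-trimethyl-4H-1,3-benzodioxin-5-yl)oxy]-3,5-dihydroxybenzoate | COC(=O)c1cc(O)cc(O)c1Oc1cc(C)c(Cl)c2OC(C)(C)OCc12 | intermediate
15 | methyl 2-[(8-chloro-2,2,7-trimethyl-4H-1,3-benzodioxin-5-yl)oxy]-3-hydroxy-5-[tri(propan-2-yl)silyloxy]benzoate | COC(=O)c1cc(O[Si](C(C)C)(C(C)C)C(C)C)cc(O)c1Oc1cc(C)c(Cl)c2OC(C)(C)OCc12 | intermediate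
16 | methyl 2-[(8-chloro-2,2,7-trimethyl-4H-1,3-benzodioxin-5-yl)oxy]-3-methoxy-5-[tri(propan-2-yl)silyloxy]benzoate | COC(=O)c1cc(O[Si](C(C)C)(C(C)C)C(C)C)cc(OC)c1Oc1cc(C)c(Cl)c2OC(C)(C)OCc12 | intermediate
17 | methyl 2-[4-chloro-3-hydroxy-2-(hydroxymethyl)-5-methylphenoxy]-3-methoxy-5-[tri(propan-2-yl)silyloxy]benzoate | COC(=O)c1cc(O[Si](C(C)C)(C(C)C)C(C)C)cc(OC)c1Oc1cc(C)c(Cl)c(O)c1CO | intermediate
18 | methyl 2-(4-chloro-2-formyl-3-hydroxy-5-methylphenoxy)-3-methoxy-5-[tri(propan-2-yl)silyloxy]benzoate | COC(=O)c1cc(O[Si](C(C)C)(C(C)C)C(C)C)cc(OC)c1Oc1cc(C)c(Cl)c(O)c1C=O | intermediate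
19 | 3-chloro-2-hydroxy-6-{2-methoxy-6-(methoxycarbonyl)-4-[tri(propan-2-yl)silyloxy]phenoxy}-4-methylbenzoic acid | COC(=O)c1cc(O[Si](C(C)C)(C(C)C)C(C)C)cc(OC)c1Oc1cc(C)c(Cl)c(O)c1C(=O)O | intermediate
20 | isodihydromaldoxin, 3-chloro-2-hydroxy-6-[4-hydroxy-2-methoxy-6-(methoxycarbonyl)phenoxy]-4-methylbenzoic acid | COC(=O)c1cc(O)cc(OC)c1Oc1cc(C)c(Cl)c(O)c1C(=O)O | target

Total step count: 13. Longest linear sequence: 11 steps (steps 1 to 4 and 7 to 13); steps 5 and 6 make the ynone in a side branch.

Steps most likely to fail

Step 7 (carries the label). The enolate may add to the ketone carbonyl or be quenched by proton transfer from the acetyl group, conjugate addition may take the alkyne carbon next to the ketone, or the cross-conjugated enolate may close too slowly, so that the adduct is lost to oligomerisation. The fallback uses known chemistry: the diaryl ether bond is made by an Ullmann-type C–O coupling of a preformed ring A iodide, setting out from phenol 4 and coming back at 16. Commercial methyl 3-hydroxy-5-methoxybenzoate (COC(=O)c1cc(O)cc(OC)c1) would be iodinated para to its hydroxyl (N-iodosuccinimide, MeCN, 0 °C) to methyl 5-hydroxy-2-iodo-3-methoxybenzoate F1. F1 would be silylated (i-Pr3SiCl, imidazole, DMF) to methyl 2-iodo-3-methoxy-5-[tri(propan-2-yl)silyloxy]benzoate F2. Coupling of F2 with 4 (CuI, N,N-dimethylglycine, Cs2CO3, dioxane, 90 °C) should give 16 directly; the ester ortho to iodine assists the coupling and the aryl chloride of 4 should stay untouched. Steps 10 to 13 then follow unchanged.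

Step 3. Chlorination may divide between C8 and C6 (ortho to the hydroxyl, para to the ring oxygen) or go on to the dichloride. In the fallback the chlorine is put in at the lactone oxidation level, where the ring oxygen is an acylal oxygen and a weak donor and the hydroxyl is hydrogen-bonded to the lactone carbonyl, so that attack para to the hydroxyl has a stronger electronic bias. This branch does not leave from a compound of the route: it replaces steps 1 to 3, sets out from commercial 2,6-dihydroxy-4-methylbenzoic acid (Cc1cc(O)c(C(=O)O)c(O)c1) and comes back at 4. The acid would be converted (acetone, (CF3CO)2O, CF3CO2H, 0 °C to rt) into 5-hydroxy-2,2,7-trimethyl-4H-1,3-benzodioxin-4-one F3 and chlorinated (SO2Cl2, CH2Cl2, 0 °C) to 8-chloro-5-hydroxy-2,2,7-trimethyl-4H-1,3-benzodioxin-4-one F4. Allylation (allyl bromide, K2CO3, acetone) would give 8-chloro-2,2,7-trimethyl-5-(prop-2-enyloxy)-4H-1,3-benzodioxin-4-one F5, and reduction (LiAlH4, THF, 0 °C) the diol 2-chloro-6-(hydroxymethyl)-3-methyl-5-(prop-2-enyloxy)phenol F6. Ketalisation (Me2C(OMe)2, PPTS, acetone) would give 8-chloro-2,2,7-trimethyl-5-(prop-2-enyloxy)-4H-1,3-benzodioxine F7, and deallylation (Pd(PPh3)4, zerovalent palladium, morpholine, THF) should return 4.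

Step 8. Silylation may not distinguish the two phenols well enough, so that the C3 silyl ether and the bis-silyl ether form beside 15. The fallback moves the differentiation from steric control of a protection to acidity control of the methylation itself; it sets out from 14 and comes back at 16. With one equivalent of NaH (DMF, 0 °C) the monophenoxide should sit mainly on the more acidic C3 oxygen (ortho to the aryloxy group). One equivalent of MeI should then give, after chromatographic removal of the C5 methyl ether and the dimethyl ether, methyl 2-[(8-chloro-2,2,7-trimethyl-4H-1,3-benzodioxin-5-yl)oxy]-5-hydroxy-3-methoxybenzoate F8. F8 has a single free phenol and is silylated (i-Pr3SiCl, imidazole, DMF) to 16.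

Further compounds
F1 | step 7 | methyl 5-hydroxy-2-iodo-3-methoxybenzoate | COC(=O)c1cc(O)cc(OC)c1I
F2 | step 7 | methyl 2-iodo-3-methoxy-5-[tri(propan-2-yl)silyloxy]benzoate | COC(=O)c1cc(O[Si](C(C)C)(C(C)C)C(C)C)cc(OC)c1I
F3 | step 3 | 5-hydroxy-2,2,7-trimethyl-4H-1,3-benzodioxin-4-one | Cc1cc(O)c2C(=O)OC(C)(C)Oc2c1
F4 | step 3 | 8-chloro-5-hydroxy-2,2,7-trimethyl-4H-1,3-benzodioxin-4-one | Cc1cc(O)c2C(=O)OC(C)(C)Oc2c1Cl
F5 | step 3 | 8-chloro-2,2,7-trimethyl-5-(prop-2-enyloxy)-4H-1,3-benzodioxin-4-one | C=CCOc1cc(C)c(Cl)c2OC(C)(C)OC(=O)c12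
F6 | step 3 | 2-chloro-6-(hydroxymethyl)-3-methyl-5-(prop-2-enyloxy)phenol | C=CCOc1cc(C)c(Cl)c(O)c1CO
F7 | step 3 | 8-chloro-2,2,7-trimethyl-5-(prop-2-enyloxy)-4H-1,3-benzodioxine | C=CCOc1cc(C)c(Cl)c2OC(C)(C)OCc12
F8 | step 8 | methyl 2-[(8-chloro-2,2,7-trimethyl-4H-1,3-benzodioxin-5-yl)oxy]-5-hydroxy-3-methoxybenzoate | COC(=O)c1cc(O)cc(OC)c1Oc1cc(C)c(Cl)c2OC(C)(C)OCc12
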